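If you want this flask's yield before any integrator runs, count powers of ten of unused coupling partner.

| flask | solid substrate | coupling partner | initiator | remark | time |
|---|---|---|---|---|---|
| gamma | 0.020 M | 0.90 equiv | 1.2 mol% | run made earlier |  |
| alpha | 0.020 M | 0.90 equiv | 5 mol% | run made earlier |  |
| epsilon | 0.030 M | 0.90 equiv | 2.5 mol% | run made earlier |  |
| flask | 0.020 M | 0.900 equiv | 2.5 mol% |  | 12 min |

| run | time / min | target / % | crystals / % |
|---|---|---|---|
| gamma | 1.00 | 12.1 | 0.1 |
| gamma | 1.33 | 17.6 | 0.4 |
| gamma | 2.00 | 25.4 | 0.5 |
| gamma | 3.00 | 37.4 | 0 |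
| gamma | 5.00 | 51.6 | 9.6 |
| gamma | 8.00 | 61.8 | 20.8 |
| gamma | 12.0 | 67.1 | 24.3 |
| alpha | 0.667 | 13.9 | 0 |
| alpha | 2.00 | 44.9 | 3.0 |
| alpha | 3.00 | 63.6 | 20.8 |
| alpha | 5.00 | 82.9 | 42.4 |
| alpha | 8.00 | 89.3 | 46.8 |
| alpha | 10.0 | 89.5 | 48.2 |
| alpha | 12.0 | 89.4 | 47.5 |
| epsilon | 2.50 | 34.3 | 5.7 |
| epsilon | 5.00 | 54.3 | 26.3 |
| epsilon | 8.00 | 67.0 | 38.5 |
| epsilon | 10.0 | 70.6 | 42.8 |
| epsilon | 12.0 | 73.2 | 44.6 |

(each reading ± 0.5 percentage points)

- a species is counted by the solid substrate in it: one ended chains B counts as two
- amounts and yields of target count crystals too
- given per volume of solution although it is solid: solid substrate, crystals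
- candidate steps: starting material + initiating radical -> chain carrier; 2 initiating radical -> ended chains A; initiator -> 2 initiating radical; 2 chain carrier -> ended chains B; crystals <-> target; solid substrate <-> starting material; coupling partner + chain carrier -> target + initiating radical
- at the start none of the solid substrate is in solution
- starting material means what is dissolved; the solid is not counted in it

- target and crystals together at 12 min, in percent of the solid substrate charged
- concentration of starting material in solution at 12 min, in percent of saturation

At 0.900 equiv the coupling partner is the limiting reagent, and alpha indeed stalls at 89.4%. Gamma at 12.0 min reads 67.1%, which by my reckoning means its unused partner has fallen by 0.594 powers of ten. Assume, as my own guess, that this count scales with initiator loading and inversely with substrate concentration, and this flask gets 1.24: its partner decades, the tenfold falls of unused coupling partner by that time. Read back through the charge, that is 84.8% for target and crystals together. Was one number enough? Alpha reckons to 89.7% against its 89.4%, a weak test, since that reading stands 0.6 percentage points below what its charge of partner allows and carries a scatter of 0.5 points, but epsilon, at the flask's loading and 0.030 M, reckons to 76.6% against 73.2%, a miss of 3.4 points. So the count passes on alpha's plateau and misses on epsilon. It gives me no figure for saturation.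

The forecast differs from my reckoning, saying 80%, and it gives 30% for saturation, where I have no figure: “The flask's relative drive of 1.44 gives about 80%.”

The flask gives 84.1% and 62.5%.

    starting material + initiating radical → chain carrier (k = 83000 M⁻¹ s⁻¹)
    2 initiating radical → ended chains A (k = 5.00 × 10⁷ M⁻¹ s⁻¹)
    initiator → 2 initiating radical (k = 0.0100 s⁻¹)
    2 chain carrier → ended chains B (k = 1.00 × 10⁷ M⁻¹ s⁻¹)
    crystals ⇌ target, rate k5*(cs5 - [target]) while solid is left; crystals form when [target] > cs5 (solubility = 8.40 mM, k = 5.70 s⁻¹)
    solid substrate ⇌ starting material, rate k6*(cs6 - [starting material]) while solid is left; crystals form when [starting material] > cs6 (solubility = 5.00 mM, k = 0.0480 s⁻¹)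
    coupling partner + chain carrier → target + initiating radical (k = 70000 M⁻¹ s⁻¹)

This flask keeps 6.5% of its coupling partner at 12.0 min, which is 1.19 decades against the reckoned 1.24. The neighbouring flask with 6.2 mol% of initiator reckons to 3.07 decades and so 89.9%. It gives 89.8%, with 0.19% of its partner left, which is 2.72 decades.

The data are simulated for an exercise; noise was put on by code.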